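**Strategy.** Atoms are numbered C1 (carbinol carbon carrying the C2–C4 chain), C10 (CHMe), C9 (CHOH), C8, C7, C6 (lactone O–CH) and C5 (ester) round the seven-membered ring. The ring is disconnected at C7–C8 and C1–C10: C8–C9(O)–C10(Me) is the footprint of a 2-oxyallyl cation, C7–C6–C5–C1 that of a furan diene whose oxygen survives as the tertiary C1 hydroxyl. One zinc-mediated, hydroxyl-directed furan–oxyallyl (4+3) cycloaddition of furyl carbinol 7 with 1,3-dibromobutan-2-one forms both bonds and sets C1 and C10. The oxygen bridge then directs exo-dihydroxylation, is opened towards C7 by β-elimination from the C9 ketone, and the C6 oxygen delivers the lactone carbon to C7.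

Key step: step 4

Remark on the chemistry: 1,3-dibromobutan-2-one (8) is taken as a catalogue compound. The facial sense of step 4 rests on the chelate model given there. The C2 carbinol centre it uses is temporary (oxidised in step 15). C11, C12 and C13 are the lactone α-carbon, carbonyl carbon and methylene carbon.

Step 1
Reactants: 1 methyl (3R)-3-hydroxybutanoate
Product: 2 methyl (3R)-3-(tert-butyldimethylsilyloxy)butanoate
Conditions: TBSCl, imidazole, DMF, 23 °C
Reagents that add atoms: tert-butyldimethylsilyl chloride, CC(C)(C)[Si](C)(C)Cl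
Why: Imidazole-promoted silylation of an unhindered secondary alcohol is routine and leaves the chiral-pool stereocentre (the future C4) untouched.

Step 2
Reactants: 2 methyl (3R)-3-(tert-butyldimethylsilyloxy)butanoate; 3 furan
Product: 6 (3R)-3-(tert-butyldimethylsilyloxy)-1-(furan-2-yl)butan-1-one, via Weinreb amide 4 (not isolated), via 2-furyllithium 5 (not isolated)
Conditions: MeNH(OMe)·HCl, iPrMgCl, THF, −20 °C; then 2-furyllithium (from 3, nBuLi, THF, 0 °C), −78 to 0 °C; aq. NH4Cl
Reagents that add atoms: none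
Why: The chloromagnesium amide turns the ester into the Weinreb amide in the flask and 2-furyllithium then adds only once because the chelated tetrahedral intermediate survives until work-up (Weinreb ketone synthesis), no stereocentre being formed or enolised.

Step 3
Reactants: 6 (3R)-3-(tert-butyldimethylsilyloxy)-1-(furan-2-yl)butan-1-one
Product: 7 (1R,3R)-3-(tert-butyldimethylsilyloxy)-1-(furan-2-yl)butan-1-ol
Conditions: (S)-2-methyl-CBS-oxazaborolidine (0.2 equiv), BH3·SMe2, THF, −30 °C; MeOH, aq. work-up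
Reagents that add atoms: none
Why: Corey–Bakshi–Shibata reduction in which the furyl ring plays the large group, so that the (S)-catalyst should deliver hydride to the face giving the (1R)-carbinol under reagent control, the remote silyloxy centre having little influence.

Step 4
Reactants: 7 (1R,3R)-3-(tert-butyldimethylsilyloxy)-1-(furan-2-yl)butan-1-ol; 8 1,3-dibromobutan-2-one (racemic)
Product: 11 (1R,2R,5R)-1-[(1R,3R)-3-(tert-butyldimethylsilyloxy)-1-hydroxybutyl]-2-methyl-8-oxabicyclo[3.2.1]oct-6-en-3-one, via ethylzinc alkoxide 9 (not isolated), via zinc oxyallyl cation 10 (not isolated)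
Conditions: Et2Zn (2.5 equiv), 8 (1.5 equiv, slow addition), THF, 0 to 23 °C
Reagents that add atoms: none
Why: Et2Zn first converts the carbinol into its ethylzinc alkoxide and, by bromine–zinc exchange on 8 and loss of bromide, generates the zinc-bound 2-oxyallyl cation, which adds across the two α-carbons of the furan in a concerted but asynchronous (4+3) cycloaddition; the closest known reaction is the Et2Zn-mediated cycloaddition of α,α'-dibromo ketones to 2-(1-hydroxyalkyl)furans. The seven-membered carbocycle and the oxygen-bridged bicycle are closed together by this suprafacial addition, through the extended transition state that the O–Zn–O chelate between alkoxide and oxyallyl oxygen enforces. C1, and with it the bridgehead C7, is set by the carbinol centre: with its C–O bond turned towards the incoming cation and its hydrogen eclipsing the furan 3-H (minimal allylic 1,3-strain), the silyloxypropyl chain covers the other face. C10 is set by the Z geometry of the zinc oxyallyl in the extended arrangement, which places the methyl group syn to the oxygen bridge (axial). The step needs head-to-head regiochemistry (methyl-bearing terminus to the substituted furan carbon); this should follow because bond formation leads between the unsubstituted, most nucleophilic furan α-carbon and the unhindered CH2 terminus of the cation, so the more congested C1–C10 bond closes last.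

Step 5
Reactants: 11 cycloadduct
Product: 12 (1R,2R,5R)-1-[(1R,3R)-3-(tert-butyldimethylsilyloxy)-1-(triethylsilyloxy)butyl]-2-methyl-8-oxabicyclo[3.2.1]oct-6-en-3-one
Conditions: TESOTf, 2,6-lutidine, CH2Cl2, −78 °C
Reagents that add atoms: triethylsilyl trifluoromethanesulfonate, CC[Si](CC)(CC)OS(=O)(=O)C(F)(F)F
Why: The silyl triflate should cap the hindered secondary carbinol at low temperature faster than the weak base can enolise the ketone, whose C10 hydrogen is equatorial and poorly aligned, so the axial methyl is kept.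

Step 6
Reactants: 12 TES ether
Product: 13 (1S,2R,5R,6S,7R)-6,7-dihydroxy-2-methyl-1-[(1R,3R)-3-(tert-butyldimethylsilyloxy)-1-(triethylsilyloxy)butyl]-8-oxabicyclo[3.2.1]octan-3-one (exo,exo-diol)
Conditions: OsO4 (2 mol %), NMO, acetone/H2O, 23 °C
Reagents that add atoms: N-methylmorpholine N-oxide, C[N+]1([O-])CCOCC1 (oxygen relayed by OsO4); water, O
Why: Upjohn dihydroxylation, in which the osmium reagent can reach the two-carbon bridge only from the exo face beside the bridging oxygen because the three-carbon ketone bridge covers the endo face, so that both new C–O bonds (C5 and C6) are set cis to the oxygen bridge.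

Step 7
Reactants: 13 exo,exo-diol; 14 (diethoxyphosphoryl)acetic acid
Product: 15 (1S,2R,5R,6S,7R)-7-hydroxy-2-methyl-3-oxo-1-[(1R,3R)-3-(tert-butyldimethylsilyloxy)-1-(triethylsilyloxy)butyl]-8-oxabicyclo[3.2.1]octan-6-yl (diethoxyphosphoryl)acetate
Conditions: 14 (1.1 equiv), DCC, DMAP (cat.), CH2Cl2, −20 to 0 °C
Reagents that add atoms: none
Why: Steglich esterification should select the C6 hydroxyl, which neighbours the unsubstituted bridgehead C7–H, over the C5 hydroxyl, which is neopentylic to the fully substituted bridgehead C1, and any acyl migration between the cis hydroxyls runs towards the same less hindered ester.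

Step 8
Reactants: 15 phosphonoacetate
Product: 16 (1R,5R,6R,7R)-5-methyl-4-oxo-6-[(1R,3R)-3-(tert-butyldimethylsilyloxy)-1-(triethylsilyloxy)butyl]-6,7-bis(trimethylsilyloxy)cyclohept-2-en-1-yl (diethoxyphosphoryl)acetate
Conditions: TMSOTf (3 equiv), Et3N (5 equiv), CH2Cl2, −78 to 0 °C
Reagents that add atoms: trimethylsilyl trifluoromethanesulfonate, C[Si](C)(C)OS(=O)(=O)C(F)(F)F
Why: Silyl-triflate/amine-mediated β-elimination of a β-alkoxy ketone: soft enolisation is possible only towards C8 (its axial hydrogen is aligned, whereas the C10 hydrogen is equatorial), silylation of the bridging oxygen then expels it from C7 to give the C7=C8 enone with C1–OTMS, and the free C5 hydroxyl is capped as its TMS ether in the same flask, no stereocentre being formed.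

Step 9
Reactants: 16 enone phosphonoacetate
Product: 19 (3aS,6R,7S,8R,8aR)-7,8-dihydroxy-6-methyl-3-methylidene-7-[(1R,3R)-3-(tert-butyldimethylsilyloxy)-1-(triethylsilyloxy)butyl]hexahydro-2H-cyclohepta[b]furan-2,5(3H)-dione, via phosphono lactone 17 (not isolated), via bis-TMS methylene lactone 18 (not isolated)
Conditions: KOtBu (1.1 equiv), THF, 0 °C; then (CH2O)n, 0 to 23 °C; then citric acid, MeOH, 23 °C
Reagents that add atoms: formaldehyde (from paraformaldehyde), C=O
Why: Tandem intramolecular Michael addition/Horner–Wadsworth–Emmons olefination: the phosphonate carbanion tethered to the C6 oxygen adds 5-exo-trig to C7 and can only give the cis-fused lactone (C7–C11 on the face of C6–O), the resulting α-phosphono lactone anion olefinates formaldehyde to the α-methylene lactone, and mild acidic methanolysis then removes only the two TMS ethers.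

Step 10
Reactants: 19 keto diol lactone
Product: 20 (3aS,6R,7R,8aR)-7-hydroxy-6-methyl-3-methylidene-7-[(1R,3R)-3-(tert-butyldimethylsilyloxy)-1-(triethylsilyloxy)butyl]tetrahydro-2H-cyclohepta[b]furan-2,5,8(3H)-trione
Conditions: Dess–Martin periodinane, NaHCO3, CH2Cl2, 0 to 23 °C
Reagents that add atoms: none
Why: Dess–Martin oxidation of the only secondary hydroxyl (C5) under buffered, non-enolising conditions erases the wrongly configured C5 centre, the tertiary C1 hydroxyl being inert.

Step 11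
Reactants: 20 diketo lactone
Product: 21 (3aS,5R,6S,7S,8S,8aR)-5,7,8-trihydroxy-6-methyl-3-methylidene-7-[(1R,3R)-3-(tert-butyldimethylsilyloxy)-1-(triethylsilyloxy)butyl]octahydro-2H-cyclohepta[b]furan-2-one
Conditions: Me4NBH(OAc)3 (10 equiv), MeCN/AcOH 1:1, −30 to 0 °C
Reagents that add atoms: none
Why: Evans–Saksena hydroxyl-directed reduction: the tertiary C1 hydroxyl binds the acetoxyborohydride and should deliver hydride from its own face to both ketones within reach (C5, α; C9, β), so that both new hydroxyls come out anti to C1–OH, the C1 side chain also covering the opposite face of C5, while lactone and enoate are not reduced by this reagent.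

Step 12
Reactants: 21 triol
Product: 22 (3aS,5R,6S,7S,8S,8aR)-5-(tert-butyldimethylsilyloxy)-7,8-dihydroxy-6-methyl-3-methylidene-7-[(1R,3R)-3-(tert-butyldimethylsilyloxy)-1-(triethylsilyloxy)butyl]octahydro-2H-cyclohepta[b]furan-2-one
Conditions: TBSOTf (1.05 equiv), 2,6-lutidine, CH2Cl2, −78 °C
Reagents that add atoms: tert-butyldimethylsilyl trifluoromethanesulfonate, CC(C)(C)[Si](C)(C)OS(=O)(=O)C(F)(F)F
Why: Site-selective silylation with one equivalent of a bulky silyl donor should take the C9 hydroxyl, which lies between CH2 and CHMe, in preference to the C5 hydroxyl flanked by the quaternary C1 and the lactone carbon C6 and to the tertiary C1 hydroxyl.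

Step 13
Reactants: 22 C9 silyl ether; 23 (2R)-2-methylbutanoic acid
Product: 24 (3aS,5R,6S,7S,8S,8aR)-5-(tert-butyldimethylsilyloxy)-7-hydroxy-6-methyl-3-methylidene-2-oxo-7-[(1R,3R)-3-(tert-butyldimethylsilyloxy)-1-(triethylsilyloxy)butyl]octahydro-2H-cyclohepta[b]furan-8-yl (2R)-2-methylbutanoate
Conditions: 23 (3 equiv), DCC, DMAP, CH2Cl2, 23 °C
Reagents that add atoms: none
Why: Steglich esterification of the only remaining secondary hydroxyl (C5) with the enantiopure acid, whose simple α-alkyl centre should be configurationally stable under carbodiimide/DMAP activation, the tertiary C1 hydroxyl not being acylated.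

Step 14
Reactants: 24 C5 ester
Product: 25 (3aS,5R,6S,7R,8S,8aR)-5-(tert-butyldimethylsilyloxy)-7-hydroxy-7-[(1R,3R)-3-(tert-butyldimethylsilyloxy)-1-hydroxybutyl]-6-methyl-3-methylidene-2-oxooctahydro-2H-cyclohepta[b]furan-8-yl (2R)-2-methylbutanoate
Conditions: PPTS (0.2 equiv), MeOH/CH2Cl2, 0 °C
Reagents that add atoms: none
Why: Acid-catalysed methanolysis distinguishes silyl ethers by size, so the triethylsilyl ether at C2 should be cleaved well before the two tert-butyldimethylsilyl ethers at C4 and C9.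

Step 15
Reactants: 25 C2 carbinol
Product: 26 (3aS,5R,6S,7S,8S,8aR)-5-(tert-butyldimethylsilyloxy)-7-[(3R)-3-(tert-butyldimethylsilyloxy)butanoyl]-7-hydroxy-6-methyl-3-methylidene-2-oxooctahydro-2H-cyclohepta[b]furan-8-yl (2R)-2-methylbutanoate
Conditions: Dess–Martin periodinane, NaHCO3, CH2Cl2, 23 °C
Reagents that add atoms: none
Why: Dess–Martin oxidation of the single free secondary hydroxyl (C2), whose stereocentre has done its work, gives the side-chain ketone under neutral conditions that spare the adjacent tertiary hydroxyl and the β-silyloxy group.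

Step 16
Reactants: 26 bis-TBS ether
Product: 27 target, (3aS,5R,6S,7S,8S,8aR)-5,7-dihydroxy-7-[(3R)-3-hydroxybutanoyl]-6-methyl-3-methylidene-2-oxooctahydro-2H-cyclohepta[b]furan-8-yl (2R)-2-methylbutanoate
Conditions: HF·pyridine, pyridine, THF, 0 to 23 °C
Reagents that add atoms: none
Why: Buffered fluoride desilylation should remove both TBS ethers without β-elimination of the C4 hydroxy ketone, conjugate addition to the α-methylene lactone or ester migration.

**Compound list**

1 | methyl (3R)-3-hydroxybutanoate | COC(=O)C[C@@H](C)O | starting material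
2 | methyl (3R)-3-(tert-butyldimethylsilyloxy)butanoate | COC(=O)C[C@@H](C)O[Si](C)(C)C(C)(C)C | intermediate
3 | furan | c1ccoc1 | starting material
4 | (3R)-3-(tert-butyldimethylsilyloxy)-N-methoxy-N-methylbutanamide (Weinreb amide) | CON(C)C(=O)C[C@@H](C)O[Si](C)(C)C(C)(C)C | intermediate
5 | 2-furyllithium | [Li]c1ccco1 | intermediate
6 | (3R)-3-(tert-butyldimethylsilyloxy)-1-(furan-2-yl)butan-1-one | O=C(C[C@@H](C)O[Si](C)(C)C(C)(C)C)c1ccco1 | intermediate
7 | (1R,3R)-3-(tert-butyldimethylsilyloxy)-1-(furan-2-yl)butan-1-ol | o1cccc1[C@H](O)C[C@@H](C)O[Si](C)(C)C(C)(C)C | intermediate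
8 | 1,3-dibromobutan-2-one (racemic) | CC(Br)C(=O)CBr | starting material
9 | ethylzinc (1R,3R)-3-(tert-butyldimethylsilyloxy)-1-(furan-2-yl)butan-1-olate | o1cccc1[C@H](O[Zn]CC)C[C@@H](C)O[Si](C)(C)C(C)(C)C | intermediate
10 | ethylzinc-bound 1-methyl-2-oxyallyl cation (bromide) | C[CH+]C(=C)O[Zn]CC.[Br-] | intermediate
11 | (1R,2R,5R)-1-[(1R,3R)-3-(tert-butyldimethylsilyloxy)-1-hydroxybutyl]-2-methyl-8-oxabicyclo[3.2.1]oct-6-en-3-one (2-methyl syn to the oxygen bridge) | C1=C[C@H]2CC(=O)[C@H](C)[C@@]1(O2)[C@H](O)C[C@@H](C)O[Si](C)(C)C(C)(C)C | intermediate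
12 | (1R,2R,5R)-1-[(1R,3R)-3-(tert-butyldimethylsilyloxy)-1-(triethylsilyloxy)butyl]-2-methyl-8-oxabicyclo[3.2.1]oct-6-en-3-one | C1=C[C@H]2CC(=O)[C@H](C)[C@@]1(O2)[C@H](O[Si](CC)(CC)CC)C[C@@H](C)O[Si](C)(C)C(C)(C)C | intermediate
13 | (1S,2R,5R,6S,7R)-6,7-dihydroxy-2-methyl-1-[(1R,3R)-3-(tert-butyldimethylsilyloxy)-1-(triethylsilyloxy)butyl]-8-oxabicyclo[3.2.1]octan-3-one (both hydroxyls exo, cis to the oxygen bridge) | O[C@@H]1[C@H]2CC(=O)[C@H](C)[C@@](O2)([C@H](O[Si](CC)(CC)CC)C[C@@H](C)O[Si](C)(C)C(C)(C)C)[C@@H]1O | intermediate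
14 | (diethoxyphosphoryl)acetic acid | CCOP(=O)(OCC)CC(=O)O | starting material
15 | (1S,2R,5R,6S,7R)-7-hydroxy-2-methyl-3-oxo-1-[(1R,3R)-3-(tert-butyldimethylsilyloxy)-1-(triethylsilyloxy)butyl]-8-oxabicyclo[3.2.1]octan-6-yl (diethoxyphosphoryl)acetate | CCOP(=O)(OCC)CC(=O)O[C@@H]1[C@H]2CC(=O)[C@H](C)[C@@](O2)([C@H](O[Si](CC)(CC)CC)C[C@@H](C)O[Si](C)(C)C(C)(C)C)[C@@H]1O | intermediate
16 | (1R,5R,6R,7R)-5-methyl-4-oxo-6-[(1R,3R)-3-(tert-butyldimethylsilyloxy)-1-(triethylsilyloxy)butyl]-6,7-bis(trimethylsilyloxy)cyclohept-2-en-1-yl (diethoxyphosphoryl)acetate | CCOP(=O)(OCC)CC(=O)O[C@@H]1C=CC(=O)[C@H](C)[C@@](O[Si](C)(C)C)([C@H](O[Si](CC)(CC)CC)C[C@@H](C)O[Si](C)(C)C(C)(C)C)[C@@H]1O[Si](C)(C)C | intermediate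
17 | cis-fused α-(diethoxyphosphoryl) lactone, the Michael adduct of 16 (epimers at the phosphonate carbon, silyl ethers as in 16) | CCOP(=O)(OCC)C1C(=O)O[C@@H]2[C@H]1CC(=O)[C@H](C)[C@@](O[Si](C)(C)C)([C@H](O[Si](CC)(CC)CC)C[C@@H](C)O[Si](C)(C)C(C)(C)C)[C@@H]2O[Si](C)(C)C | intermediate
18 | 7,8-bis(trimethylsilyl) ether of 19 | C=C1C(=O)O[C@@H]2[C@H]1CC(=O)[C@H](C)[C@@](O[Si](C)(C)C)([C@H](O[Si](CC)(CC)CC)C[C@@H](C)O[Si](C)(C)C(C)(C)C)[C@@H]2O[Si](C)(C)C | intermediate
19 | (3aS,6R,7S,8R,8aR)-7,8-dihydroxy-6-methyl-3-methylidene-7-[(1R,3R)-3-(tert-butyldimethylsilyloxy)-1-(triethylsilyloxy)butyl]hexahydro-2H-cyclohepta[b]furan-2,5(3H)-dione | C=C1C(=O)O[C@@H]2[C@H]1CC(=O)[C@H](C)[C@@](O)([C@H](O[Si](CC)(CC)CC)C[C@@H](C)O[Si](C)(C)C(C)(C)C)[C@@H]2O | intermediate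
20 | (3aS,6R,7R,8aR)-7-hydroxy-6-methyl-3-methylidene-7-[(1R,3R)-3-(tert-butyldimethylsilyloxy)-1-(triethylsilyloxy)butyl]tetrahydro-2H-cyclohepta[b]furan-2,5,8(3H)-trione | C=C1C(=O)O[C@@H]2[C@H]1CC(=O)[C@H](C)[C@@](O)([C@H](O[Si](CC)(CC)CC)C[C@@H](C)O[Si](C)(C)C(C)(C)C)C2=O | intermediate
21 | (3aS,5R,6S,7S,8S,8aR)-5,7,8-trihydroxy-6-methyl-3-methylidene-7-[(1R,3R)-3-(tert-butyldimethylsilyloxy)-1-(triethylsilyloxy)butyl]octahydro-2H-cyclohepta[b]furan-2-one | C=C1C(=O)O[C@@H]2[C@H]1C[C@@H](O)[C@H](C)[C@@](O)([C@H](O[Si](CC)(CC)CC)C[C@@H](C)O[Si](C)(C)C(C)(C)C)[C@H]2O | intermediate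
22 | (3aS,5R,6S,7S,8S,8aR)-5-(tert-butyldimethylsilyloxy)-7,8-dihydroxy-6-methyl-3-methylidene-7-[(1R,3R)-3-(tert-butyldimethylsilyloxy)-1-(triethylsilyloxy)butyl]octahydro-2H-cyclohepta[b]furan-2-one | C=C1C(=O)O[C@@H]2[C@H]1C[C@@H](O[Si](C)(C)C(C)(C)C)[C@H](C)[C@@](O)([C@H](O[Si](CC)(CC)CC)C[C@@H](C)O[Si](C)(C)C(C)(C)C)[C@H]2O | intermediate
23 | (2R)-2-methylbutanoic acid | CC[C@@H](C)C(=O)O | starting material
24 | (3aS,5R,6S,7S,8S,8aR)-5-(tert-butyldimethylsilyloxy)-7-hydroxy-6-methyl-3-methylidene-2-oxo-7-[(1R,3R)-3-(tert-butyldimethylsilyloxy)-1-(triethylsilyloxy)butyl]octahydro-2H-cyclohepta[b]furan-8-yl (2R)-2-methylbutanoate | C=C1C(=O)O[C@@H]2[C@H]1C[C@@H](O[Si](C)(C)C(C)(C)C)[C@H](C)[C@@](O)([C@H](O[Si](CC)(CC)CC)C[C@@H](C)O[Si](C)(C)C(C)(C)C)[C@H]2OC(=O)[C@H](C)CC | intermediate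
25 | (3aS,5R,6S,7R,8S,8aR)-5-(tert-butyldimethylsilyloxy)-7-hydroxy-7-[(1R,3R)-3-(tert-butyldimethylsilyloxy)-1-hydroxybutyl]-6-methyl-3-methylidene-2-oxooctahydro-2H-cyclohepta[b]furan-8-yl (2R)-2-methylbutanoate | C=C1C(=O)O[C@@H]2[C@H]1C[C@@H](O[Si](C)(C)C(C)(C)C)[C@H](C)[C@@](O)([C@H](O)C[C@@H](C)O[Si](C)(C)C(C)(C)C)[C@H]2OC(=O)[C@H](C)CC | intermediate
26 | (3aS,5R,6S,7S,8S,8aR)-5-(tert-butyldimethylsilyloxy)-7-[(3R)-3-(tert-butyldimethylsilyloxy)butanoyl]-7-hydroxy-6-methyl-3-methylidene-2-oxooctahydro-2H-cyclohepta[b]furan-8-yl (2R)-2-methylbutanoate | C=C1C(=O)O[C@@H]2[C@H]1C[C@@H](O[Si](C)(C)C(C)(C)C)[C@H](C)[C@@](O)(C(=O)C[C@@H](C)O[Si](C)(C)C(C)(C)C)[C@H]2OC(=O)[C@H](C)CC | intermediate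
27 | (3aS,5R,6S,7S,8S,8aR)-5,7-dihydroxy-7-[(3R)-3-hydroxybutanoyl]-6-methyl-3-methylidene-2-oxooctahydro-2H-cyclohepta[b]furan-8-yl (2R)-2-methylbutanoate | C=C1C(=O)O[C@@H]2[C@H]1C[C@@H](O)[C@H](C)[C@@](O)(C(=O)C[C@@H](C)O)[C@H]2OC(=O)[C@H](C)CC | target

**Step count and risks**

Total step count: 16. Longest linear sequence: 16 steps (1 to 27); 3, 8, 14 and 23 enter as purchased building blocks.

Steps most likely to fail:

1. Step 4. The cation may add in the head-to-tail orientation or through an unchelated, compact arrangement, which would erode regio-, facial and C10 selectivity. The fallback makes the same two ring bonds from 7 by a rhodium vinylcarbenoid (4+3) reaction whose orientation is fixed by the order of its events, and returns at 12. Compound 7 is silylated (TESCl, imidazole, DMF) to its TES ether F1. Methyl 2-diazo-3-oxobutanoate is silylated (TBSOTf, Et3N) to the vinyldiazo ester F2. F1 and F2 with Rh2(S-DOSP)4 (hexane, −78 to 23 °C) should undergo cyclopropanation of the unsubstituted furan double bond followed by divinylcyclopropane Cope rearrangement to the oxabicyclic silyl enol ether ester F3; the enantiomeric catalyst is available if the sense is mismatched with the C2 centre. Buffered fluoride (TBAF, AcOH, THF, −40 °C) frees the β-keto ester F4. Its dianion (NaH, then nBuLi, THF, 0 °C) is methylated with MeI at the γ-carbon (C10) from the face of the oxygen bridge to give the methylated β-keto ester F5. Krapcho dealkoxycarbonylation (LiCl, wet DMSO, 120 °C) then gives 12.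

2. Step 8. Silylation and enolisation of the acidic phosphonoacetate methylene may compete with the bridge opening, and the Lewis acid may drive uncontrolled conjugate additions or loss of the C1 silyloxy group to a dienone. The fallback keeps the phosphonate out of this step, sets out from 13 and returns at 16. Compound 13 is esterified at the C6 hydroxyl with bromoacetic acid (DCC, DMAP, CH2Cl2, −20 °C) to the bromoacetate F6. TMSOTf with the hindered base iPr2NEt (CH2Cl2, −78 to 0 °C) opens the bridge and caps the C5 hydroxyl to give the bis-TMS enone bromoacetate F7. An Arbuzov reaction with P(OEt)3 (80 °C) then installs the phosphonate and gives 16.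

3. Step 11. Diketone 20 may undergo α-ketol shift or retro-aldol cleavage before it is reduced, or hydride may reach C5 from the wrong face. The fallback inverts C5 on the rigid bicycle instead, sets out from 15 and returns at 21. Compound 15 is oxidised (Dess–Martin periodinane, NaHCO3, CH2Cl2) to the bicyclic C5 ketone F8. NaBH4 (MeOH/CH2Cl2, −78 °C, one equivalent) should attack this activated ketone from the exo face to give the endo alcohol F9. TMSOTf/Et3N gives the bis-TMS enone F10. KOtBu then paraformaldehyde give, through the phosphono lactone F11 and the bis-TMS methylene lactone F12, after citric acid in MeOH, the keto lactone F13 (the C5 epimer of 19). Me4NBH(OAc)3 then reduces only the C9 ketone under direction of the C1 hydroxyl and gives 21.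

**Further compounds**

F1 | step 4 | triethylsilyl ether of 7 | o1cccc1[C@H](O[Si](CC)(CC)CC)C[C@@H](C)O[Si](C)(C)C(C)(C)C
F2 | step 4 | methyl 2-diazo-3-(tert-butyldimethylsilyloxy)but-3-enoate | COC(=O)C(=[N+]=[N-])C(=C)O[Si](C)(C)C(C)(C)C
F3 | step 4 | methyl 3-(tert-butyldimethylsilyloxy)-5-[(1R,3R)-3-(tert-butyldimethylsilyloxy)-1-(triethylsilyloxy)butyl]-8-oxabicyclo[3.2.1]octa-2,6-diene-2-carboxylate (bridgeheads as in 12) | C1=C[C@H]2C(C(=O)OC)=C(O[Si](C)(C)C(C)(C)C)C[C@@]1(O2)[C@H](O[Si](CC)(CC)CC)C[C@@H](C)O[Si](C)(C)C(C)(C)C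
F4 | step 4 | methyl 3-oxo-5-[(1R,3R)-3-(tert-butyldimethylsilyloxy)-1-(triethylsilyloxy)butyl]-8-oxabicyclo[3.2.1]oct-6-ene-2-carboxylate (C2 epimers, keto/enol) | C1=C[C@H]2C(C(=O)OC)C(=O)C[C@@]1(O2)[C@H](O[Si](CC)(CC)CC)C[C@@H](C)O[Si](C)(C)C(C)(C)C
F5 | step 4 | methyl 4-methyl-3-oxo-5-[(1R,3R)-3-(tert-butyldimethylsilyloxy)-1-(triethylsilyloxy)butyl]-8-oxabicyclo[3.2.1]oct-6-ene-2-carboxylate (4-methyl syn to the oxygen bridge) | C1=C[C@H]2C(C(=O)OC)C(=O)[C@H](C)[C@@]1(O2)[C@H](O[Si](CC)(CC)CC)C[C@@H](C)O[Si](C)(C)C(C)(C)C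
F6 | step 8 | C6 bromoacetate of diol 13 | BrCC(=O)O[C@@H]1[C@H]2CC(=O)[C@H](C)[C@@](O2)([C@H](O[Si](CC)(CC)CC)C[C@@H](C)O[Si](C)(C)C(C)(C)C)[C@@H]1O
F7 | step 8 | bromoacetate analogue of enone 16 | BrCC(=O)O[C@@H]1C=CC(=O)[C@H](C)[C@@](O[Si](C)(C)C)([C@H](O[Si](CC)(CC)CC)C[C@@H](C)O[Si](C)(C)C(C)(C)C)[C@@H]1O[Si](C)(C)C
F8 | step 11 | bicyclic C5 ketone from 15 | CCOP(=O)(OCC)CC(=O)O[C@@H]1[C@H]2CC(=O)[C@H](C)[C@@](O2)([C@H](O[Si](CC)(CC)CC)C[C@@H](C)O[Si](C)(C)C(C)(C)C)C1=O
F9 | step 11 | C5 epimer of 15 (endo hydroxyl) | CCOP(=O)(OCC)CC(=O)O[C@@H]1[C@H]2CC(=O)[C@H](C)[C@@](O2)([C@H](O[Si](CC)(CC)CC)C[C@@H](C)O[Si](C)(C)C(C)(C)C)[C@H]1O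
F10 | step 11 | C5 epimer of enone 16 | CCOP(=O)(OCC)CC(=O)O[C@@H]1C=CC(=O)[C@H](C)[C@@](O[Si](C)(C)C)([C@H](O[Si](CC)(CC)CC)C[C@@H](C)O[Si](C)(C)C(C)(C)C)[C@H]1O[Si](C)(C)C
F11 | step 11 | C5 epimer of phosphono lactone 17 | CCOP(=O)(OCC)C1C(=O)O[C@@H]2[C@H]1CC(=O)[C@H](C)[C@@](O[Si](C)(C)C)([C@H](O[Si](CC)(CC)CC)C[C@@H](C)O[Si](C)(C)C(C)(C)C)[C@H]2O[Si](C)(C)C
F12 | step 11 | C5 epimer of bis-TMS methylene lactone 18 | C=C1C(=O)O[C@@H]2[C@H]1CC(=O)[C@H](C)[C@@](O[Si](C)(C)C)([C@H](O[Si](CC)(CC)CC)C[C@@H](C)O[Si](C)(C)C(C)(C)C)[C@H]2O[Si](C)(C)C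
F13 | step 11 | C5 epimer of keto lactone 19 | C=C1C(=O)O[C@@H]2[C@H]1CC(=O)[C@H](C)[C@@](O)([C@H](O[Si](CC)(CC)CC)C[C@@H](C)O[Si](C)(C)C(C)(C)C)[C@H]2O
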